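## Retrosynthetic overview

1. Rings: A is the 1,4-dioxygenated ring, B the para-phenylene, C the catechol-type ring, D the meta-phenylene. Target 22, an 18-membered macrocycle, is traced back through O-demethylation to an intramolecular Ullmann closure of the ring B–O–ring C ether in seco-phenol 20.
2. The strategy rests on ring A: a benzene with free OH on C1, the ether oxygen to ring D on C4 (para), the CH2CH2 link to ring B on C5 next to that ether, and CH at C2, C3 and C6. A chromium alkenyl(oxy)carbene, an alkyne and CO deliver exactly this pattern: carbene carbon to C4, alkene carbons to C5 and C6, CO to C1, alkyne carbons to C2 and C3.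
3. Ring A is therefore disconnected to aryloxy(alkenyl)carbene 14 and trimethylsilylacetylene 15. The hindered C4–O–ring D bond is made beforehand by addition–elimination of phenol 12 at the carbene carbon.
4. Carbene 14 comes from raspberry ketone 1 (Shapiro vinyllithium, Cr(CO)6) and bibenzyl phenol 12 (Wittig reaction and diimide reduction from 8 and 10).
5. Ring order: rings B, C and D are bought, ring A is built in step 8, the macrocycle is closed in step 12.

Key step: step 8

Remark: the ring B phenol is carried as a triisopropylsilyl ether, chosen to withstand n-BuLi, acetyl bromide and K2CO3/MeI. Both alkyne-derived carbons end as CH, so the position SiMe3 takes in step 8 does not affect the route; the expected ortho-silyl phenol is drawn as 17.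

## Route

Step 1
Reactants: 1 4-(4-hydroxyphenyl)butan-2-one
Product: 2 4-[4-(triisopropylsilyloxy)phenyl]butan-2-one
Conditions: TIPSCl, imidazole, DMF, rt
Reagents that add atoms: triisopropylsilyl chloride, CC(C)[Si](Cl)(C(C)C)C(C)C
Why: Imidazole-promoted silylation of the phenol leaves the methyl ketone untouched and gives a silyl ether that should survive n-BuLi, acetyl bromide at low temperature and carbonate base.

Step 2
Reactants: 2 4-[4-(triisopropylsilyloxy)phenyl]butan-2-one
Product: 3 N'-{4-[4-(triisopropylsilyloxy)phenyl]butan-2-ylidene}-2,4,6-triisopropylbenzenesulfonohydrazide (mainly E)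
Conditions: 2,4,6-triisopropylbenzenesulfonyl hydrazide, MeCN, cat. HCl, rt
Reagents that add atoms: 2,4,6-triisopropylbenzenesulfonyl hydrazide, NNS(=O)(=O)c1c(C(C)C)cc(C(C)C)cc1C(C)C
Why: Hydrazone condensation of a methyl ketone should give mainly the E isomer with NH on the methyl side, which later directs deprotonation to the methyl group.

Step 3
Reactants: 3 the trisylhydrazone; 4 hexacarbonylchromium
Product: 7 tetramethylammonium pentacarbonyl{1-oxido-2-methylidene-4-[4-(triisopropylsilyloxy)phenyl]butylidene}chromate, via vinyllithium 5 (not isolated), via lithium acylchromate 6 (not isolated)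
Conditions: n-BuLi (2.05 equiv), THF, −78 to 0 °C; Cr(CO)6, THF, 0 °C to rt; Me4NBr, H2O, CH2Cl2 extraction
Reagents that add atoms: tetramethylammonium bromide, C[N+](C)(C)C.[Br-]
Why: In a Shapiro reaction the dianion (NH and the syn methyl group deprotonated) loses sulfinate and N2 to give 2-lithio-1-alkene 5, which adds to a CO ligand as in the Fischer carbene synthesis, and cation exchange gives the storable ammonium acylate.

Step 4
Reactants: 8 3-(hydroxymethyl)phenol
Product: 9 (3-hydroxybenzyl)triphenylphosphonium bromide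
Conditions: PPh3·HBr, MeCN, reflux
Reagents that add atoms: triphenylphosphine hydrobromide, Br.c1ccc(cc1)P(c1ccccc1)c1ccccc1
Why: HBr converts the benzylic alcohol into the benzylic bromide, which PPh3 quaternises in the same flask, while the phenol does not react.

Step 5
Reactants: 9 (3-hydroxybenzyl)triphenylphosphonium bromide; 10 3-bromo-4-methoxybenzaldehyde
Product: 11 3-[2-(3-bromo-4-methoxyphenyl)ethenyl]phenol (E/Z mixture)
Conditions: t-BuOK (2.2 equiv), THF, 0 °C to rt; then 1 M HCl
Reagents that add atoms: none
Why: Wittig olefination of the semi-stabilised ylide, with the second equivalent of base only deprotonating the phenol, should give the stilbene as an E/Z mixture whose geometry is erased in step 6.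

Step 6
Reactants: 11 3-[2-(3-bromo-4-methoxyphenyl)ethenyl]phenol
Product: 12 3-[2-(3-bromo-4-methoxyphenyl)ethyl]phenol
Conditions: TsNHNH2, NaOAc, DME/H2O, reflux
Reagents that add atoms: none
Why: Diimide reduction transfers H2 to the stilbene C=C by concerted syn addition and spares the aryl bromide, which hydrogenation over palladium would endanger.

Step 7
Reactants: 7 the tetramethylammonium acylchromate; 12 3-[2-(3-bromo-4-methoxyphenyl)ethyl]phenol
Product: 14 pentacarbonyl[{3-[2-(3-bromo-4-methoxyphenyl)ethyl]phenoxy}{4-[4-(triisopropylsilyloxy)phenyl]but-1-en-2-yl}methylidene]chromium, via acetoxycarbene complex 13 (not isolated)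
Conditions: AcBr, CH2Cl2, −40 °C; then 12, −40 to 0 °C
Reagents that add atoms: none
Why: O-acylation of the acylchromate gives acyloxycarbene 13, a mixed-anhydride-like species whose carbene carbon undergoes addition–elimination with the phenol, which is the established acyl halide route to alkoxy- and aryloxycarbene complexes.

Step 8
Reactants: 14 the aryloxy(alkenyl)carbene complex; 15 ethynyltrimethylsilane
Product: 17 4-{3-[2-(3-bromo-4-methoxyphenyl)ethyl]phenoxy}-5-{2-[4-(triisopropylsilyloxy)phenyl]ethyl}-2-(trimethylsilyl)phenol, via tricarbonylchromium arene complex 16 (not isolated)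
Conditions: 15 (2 equiv), THF (0.05 M), 50 °C, Ar; then air, light, MeCN, rt
Reagents that add atoms: none
Why: Proposed new method: thermal loss of one CO from 14 lets the alkyne bind and insert into the Cr=C bond, CO insertion then gives a chromium-bound dienylketene, and 6π-electrocyclic closure onto the terminal CH2 of the alkene followed by tautomerisation should give the phenol as its tricarbonylchromium complex 16, which air releases as 17. The closest known reaction is the Dötz benzannulation of alkoxy(alkenyl)carbene complexes of zerovalent chromium (for example the isopropenyl methoxy complex) with silyl alkynes; the new element is the aryloxy group on the carbene carbon, which donates less, so CO loss is easier but the intermediates are less stabilised. Ring A closes in the 6π-electrocyclisation mode, with the carbene carbon becoming C4 (ether), the alkene carbons C5 and C6, the inserted CO C1 (hydroxyl) and the alkyne carbons C2 and C3. No stereocentre is formed. The step needs phenol formation to win over cyclobutenone, furan and cyclopentannulation channels, which an alkenyl rather than aryl carbene substituent and a donor solvent at moderate temperature favour, and it needs uptake of a single alkyne, which the bulky SiMe3 group secures. SiMe3 is expected next to C1 on steric grounds, but either orientation, or migration of silicon to oxygen, converges on 18 in step 9.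

Step 9
Reactants: 17 the ortho-silyl phenol
Product: 18 4-{3-[2-(3-bromo-4-methoxyphenyl)ethyl]phenoxy}-3-{2-[4-(triisopropylsilyloxy)phenyl]ethyl}phenol
Conditions: TFA, CH2Cl2, 0 °C to rt
Reagents that add atoms: none
Why: Protodesilylation by ipso-protonation at the silyl-bearing carbon, activated by the ortho hydroxyl, should remove SiMe3 while the aryl triisopropylsilyl ether is stable to TFA at this temperature.

Step 10
Reactants: 18 the ring A phenol
Product: 19 1-{3-[2-(3-bromo-4-methoxyphenyl)ethyl]phenoxy}-4-methoxy-2-{2-[4-(triisopropylsilyloxy)phenyl]ethyl}benzene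
Conditions: MeI, K2CO3, acetone, 50 °C
Reagents that add atoms: iodomethane, CI
Why: Williamson methylation of the only free phenol, under carbonate conditions that do not cleave the triisopropylsilyl ether, masks the ring A oxygen so that only the ring B phenol can couple later.

Step 11
Reactants: 19 the methyl ether
Product: 20 4-[2-(2-{3-[2-(3-bromo-4-methoxyphenyl)ethyl]phenoxy}-5-methoxyphenyl)ethyl]phenol
Conditions: TBAF, THF, 0 °C; then 1 M HCl
Reagents that add atoms: none
Why: Fluoride-induced desilylation cleaves the aryl silyl ether selectively and exposes the ring B phenol while the methyl ethers, the diaryl ether and the aryl bromide remain.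

Step 12
Reactants: 20 the seco-phenol
Product: 21 the macrocyclic di-O-methyl ether of the target
Conditions: CuI (30 mol%), N,N-dimethylglycine hydrochloride (60 mol%), Cs2CO3, 1,4-dioxane, 100 °C, syringe-pump addition to 2 mM
Reagents that add atoms: none
Why: Ligand-accelerated intramolecular Ullmann diaryl ether coupling joins the only phenol to the only aryl bromide, and high dilution should favour closure of the 18-membered ring over oligomers.

Step 13
Reactants: 21 the macrocyclic di-O-methyl ether
Product: 22 CNP0135015.0 (target)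
Conditions: BBr3, CH2Cl2, −78 °C to rt; then H2O
Reagents that add atoms: none
Why: BBr3 demethylation cleaves both aryl methyl ethers through aryloxyboranes without breaking the diaryl ether bonds, and hydrolysis should give the two free phenols of the target.

## Compound list

1 | 4-(4-hydroxyphenyl)butan-2-one | CC(=O)CCc1ccc(O)cc1 | starting material
2 | 4-[4-(triisopropylsilyloxy)phenyl]butan-2-one | CC(=O)CCc1ccc(O[Si](C(C)C)(C(C)C)C(C)C)cc1 | intermediate
3 | N'-{4-[4-(triisopropylsilyloxy)phenyl]butan-2-ylidene}-2,4,6-triisopropylbenzenesulfonohydrazide (E) | C/C(CCc1ccc(O[Si](C(C)C)(C(C)C)C(C)C)cc1)=N\NS(=O)(=O)c1c(C(C)C)cc(C(C)C)cc1C(C)C | intermediate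
4 | hexacarbonylchromium | O=C=[Cr](=C=O)(=C=O)(=C=O)(=C=O)=C=O | starting material
5 | {4-[4-(triisopropylsilyloxy)phenyl]but-1-en-2-yl}lithium | [Li]C(=C)CCc1ccc(O[Si](C(C)C)(C(C)C)C(C)C)cc1 | intermediate
6 | lithium pentacarbonyl{1-oxido-2-methylidene-4-[4-(triisopropylsilyloxy)phenyl]butylidene}chromate | [Li+].[O-]C(C(=C)CCc1ccc(O[Si](C(C)C)(C(C)C)C(C)C)cc1)=[Cr](=C=O)(=C=O)(=C=O)(=C=O)=C=O | intermediate
7 | tetramethylammonium pentacarbonyl{1-oxido-2-methylidene-4-[4-(triisopropylsilyloxy)phenyl]butylidene}chromate | C[N+](C)(C)C.[O-]C(C(=C)CCc1ccc(O[Si](C(C)C)(C(C)C)C(C)C)cc1)=[Cr](=C=O)(=C=O)(=C=O)(=C=O)=C=O | intermediate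
8 | 3-(hydroxymethyl)phenol | OCc1cccc(O)c1 | starting material
9 | (3-hydroxybenzyl)triphenylphosphonium bromide | [Br-].Oc1cccc(C[P+](c2ccccc2)(c2ccccc2)c2ccccc2)c1 | intermediate
10 | 3-bromo-4-methoxybenzaldehyde | COc1ccc(C=O)cc1Br | starting material
11 | 3-[2-(3-bromo-4-methoxyphenyl)ethenyl]phenol (E/Z mixture, geometry not defined) | Oc1cccc(C=Cc2ccc(OC)c(Br)c2)c1 | intermediate
12 | 3-[2-(3-bromo-4-methoxyphenyl)ethyl]phenol | Oc1cccc(CCc2ccc(OC)c(Br)c2)c1 | intermediate
13 | pentacarbonyl[acetoxy{4-[4-(triisopropylsilyloxy)phenyl]but-1-en-2-yl}methylidene]chromium | CC(=O)OC(C(=C)CCc1ccc(O[Si](C(C)C)(C(C)C)C(C)C)cc1)=[Cr](=C=O)(=C=O)(=C=O)(=C=O)=C=O | intermediate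
14 | pentacarbonyl[{3-[2-(3-bromo-4-methoxyphenyl)ethyl]phenoxy}{4-[4-(triisopropylsilyloxy)phenyl]but-1-en-2-yl}methylidene]chromium | O=C=[Cr](=C=O)(=C=O)(=C=O)(=C=O)=C(Oc1cccc(CCc2ccc(OC)c(Br)c2)c1)C(=C)CCc1ccc(O[Si](C(C)C)(C(C)C)C(C)C)cc1 | intermediate
15 | ethynyltrimethylsilane | C#C[Si](C)(C)C | starting material
16 | tricarbonylchromium complex of 17, chromium bound η6 to ring A (written as two parts) | Oc1cc(CCc2ccc(O[Si](C(C)C)(C(C)C)C(C)C)cc2)c(Oc2cccc(CCc3ccc(OC)c(Br)c3)c2)cc1[Si](C)(C)C.O=C=[Cr](=C=O)=C=O | intermediate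
17 | 4-{3-[2-(3-bromo-4-methoxyphenyl)ethyl]phenoxy}-5-{2-[4-(triisopropylsilyloxy)phenyl]ethyl}-2-(trimethylsilyl)phenol | Oc1cc(CCc2ccc(O[Si](C(C)C)(C(C)C)C(C)C)cc2)c(Oc2cccc(CCc3ccc(OC)c(Br)c3)c2)cc1[Si](C)(C)C | intermediate
18 | 4-{3-[2-(3-bromo-4-methoxyphenyl)ethyl]phenoxy}-3-{2-[4-(triisopropylsilyloxy)phenyl]ethyl}phenol | Oc1ccc(Oc2cccc(CCc3ccc(OC)c(Br)c3)c2)c(CCc2ccc(O[Si](C(C)C)(C(C)C)C(C)C)cc2)c1 | intermediate
19 | 1-{3-[2-(3-bromo-4-methoxyphenyl)ethyl]phenoxy}-4-methoxy-2-{2-[4-(triisopropylsilyloxy)phenyl]ethyl}benzene | COc1ccc(Oc2cccc(CCc3ccc(OC)c(Br)c3)c2)c(CCc2ccc(O[Si](C(C)C)(C(C)C)C(C)C)cc2)c1 | intermediate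
20 | 4-[2-(2-{3-[2-(3-bromo-4-methoxyphenyl)ethyl]phenoxy}-5-methoxyphenyl)ethyl]phenol | COc1ccc(Oc2cccc(CCc3ccc(OC)c(Br)c3)c2)c(CCc2ccc(O)cc2)c1 | intermediate
21 | macrocyclic di-O-methyl ether of the target (18-membered ring, OMe on ring A and ring C) | COc1ccc2c(c1)CCc1ccc(cc1)Oc1cc(ccc1OC)CCc1cccc(c1)O2 | intermediate
22 | CNP0135015.0 | Oc1ccc2c(c1)CCc1ccc(cc1)Oc1cc(ccc1O)CCc1cccc(c1)O2 | target

## Step count and risks

Total step count: 13. Longest linear sequence: 10 steps (1 to 22 through steps 1, 2, 3, 7–13; the branch from 8 is equally long).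

Steps most likely to fail:

1. Step 8 (proposed new method). The less stabilised aryloxycarbene may lose its carbene ligand before alkyne uptake, or the vinylketene stage may divert to cyclobutenone or furan formation instead of electrocyclic closure. The fallback uses known chemistry and buys ring A instead of building it. It sets out from 12: nucleophilic aromatic substitution on 2-fluoro-5-methoxybenzaldehyde (K2CO3, DMF, 120 °C) should give 2-{3-[2-(3-bromo-4-methoxyphenyl)ethyl]phenoxy}-5-methoxybenzaldehyde F1. Wittig reaction of F1 with (4-hydroxybenzyl)triphenylphosphonium bromide F2 (made from 4-hydroxybenzyl alcohol and PPh3·HBr as in step 4; t-BuOK, 2.2 equiv, THF) should give 4-[2-(2-{3-[2-(3-bromo-4-methoxyphenyl)ethyl]phenoxy}-5-methoxyphenyl)ethenyl]phenol F3. Diimide reduction as in step 6 returns to the route at 20.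

2. Step 7. The acyloxycarbene may break down thermally before the weakly nucleophilic phenol adds, or the phenol may attack the acetyl carbon and regenerate the acylate. The fallback makes the ring D–O–ring A bond on an activated fluoroarene and the ring A–ring B link by alkyne coupling, so no carbene is needed. It sets out from 11: nucleophilic aromatic substitution on 2-fluoro-5-methoxybenzaldehyde (K2CO3, DMF, 120 °C) should give 2-{3-[2-(3-bromo-4-methoxyphenyl)ethenyl]phenoxy}-5-methoxybenzaldehyde F4. Ohira–Bestmann homologation (dimethyl (1-diazo-2-oxopropyl)phosphonate, K2CO3, MeOH) should give 2-bromo-4-{2-[3-(2-ethynyl-4-methoxyphenoxy)phenyl]ethenyl}-1-methoxybenzene F5. Sonogashira coupling with 4-iodophenol (PdCl2(PPh3)2, CuI, Et3N, rt, where the iodide reacts ahead of the ring C bromide) should give 4-[(2-{3-[2-(3-bromo-4-methoxyphenyl)ethenyl]phenoxy}-5-methoxyphenyl)ethynyl]phenol F6. Excess diimide (TsNHNH2, NaOAc) saturates alkyne and alkene together and returns to the route at 20.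

3. Step 12. Intermolecular coupling to oligomers and reductive loss of bromine from the hindered, electron-rich ring C bromide may outrun ring closure. The fallback turns the bromide into the nucleophilic partner of an oxidative copper coupling at room temperature. It sets out from 20: Miyaura borylation (B2pin2, PdCl2(dppf), KOAc, dioxane, 90 °C) should give 4-[2-(2-{3-[2-(4-methoxy-3-(4,4,5,5-tetramethyl-1,3,2-dioxaborolan-2-yl)phenyl)ethyl]phenoxy}-5-methoxyphenyl)ethyl]phenol F7. Transesterification with diethanolamine followed by dilute HCl should give the boronic acid [5-(2-{3-[2-(2-{4-hydroxyphenyl}ethyl)-4-methoxyphenoxy]phenyl}ethyl)-2-methoxyphenyl]boronic acid F8. Chan–Lam–Evans macrocyclisation (Cu(OAc)2, Et3N, 4 Å molecular sieves, CH2Cl2, air, 2 mM) returns to the route at 21.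

## Further compounds

F1 | step 8 | 2-{3-[2-(3-bromo-4-methoxyphenyl)ethyl]phenoxy}-5-methoxybenzaldehyde | COc1ccc(Oc2cccc(CCc3ccc(OC)c(Br)c3)c2)c(C=O)c1
F2 | step 8 | (4-hydroxybenzyl)triphenylphosphonium bromide | [Br-].Oc1ccc(C[P+](c2ccccc2)(c2ccccc2)c2ccccc2)cc1
F3 | step 8 | 4-[2-(2-{3-[2-(3-bromo-4-methoxyphenyl)ethyl]phenoxy}-5-methoxyphenyl)ethenyl]phenol (E/Z mixture) | COc1ccc(Oc2cccc(CCc3ccc(OC)c(Br)c3)c2)c(C=Cc2ccc(O)cc2)c1
F4 | step 7 | 2-{3-[2-(3-bromo-4-methoxyphenyl)ethenyl]phenoxy}-5-methoxybenzaldehyde (E/Z mixture) | COc1ccc(Oc2cccc(C=Cc3ccc(OC)c(Br)c3)c2)c(C=O)c1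
F5 | step 7 | 2-bromo-4-{2-[3-(2-ethynyl-4-methoxyphenoxy)phenyl]ethenyl}-1-methoxybenzene (E/Z mixture) | COc1ccc(Oc2cccc(C=Cc3ccc(OC)c(Br)c3)c2)c(C#C)c1
F6 | step 7 | 4-[(2-{3-[2-(3-bromo-4-methoxyphenyl)ethenyl]phenoxy}-5-methoxyphenyl)ethynyl]phenol (E/Z mixture) | COc1ccc(Oc2cccc(C=Cc3ccc(OC)c(Br)c3)c2)c(C#Cc2ccc(O)cc2)c1
F7 | step 12 | pinacol boronate of 20 (Bpin in place of Br on ring C) | COc1ccc(Oc2cccc(CCc3ccc(OC)c(B4OC(C)(C)C(C)(C)O4)c3)c2)c(CCc2ccc(O)cc2)c1
F8 | step 12 | boronic acid of 20 (B(OH)2 in place of Br on ring C) | COc1ccc(Oc2cccc(CCc3ccc(OC)c(B(O)O)c3)c2)c(CCc2ccc(O)cc2)c1
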